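**Retrosynthetic overview**
1. Target ⇐ C12-hydroxylation of the 11,14-quinone ⇐ CAN oxidation of a hydroquinone dimethyl ether.
2. 20,7β-Lactone and 6α-OH ⇐ α-epoxidation of a Δ6 acid with anti opening at benzylic C7 by the C20 carboxylate, after unlocking a 19,20-lactone.
3. Ring B ⇐ Friedel–Crafts closure (C7–C8) of a C5 vinyl carbinol, then Δ5→Δ6 isomerisation that sets H-5 trans.
4. C4 ⇐ methylation, then hydroxymethylation trapped as the 19,20-lactone (C19 cis to C20).
5. Ring A and C10 ⇐ enantioselective ring expansion of cyclopentanone by an aryl diazoacetate (1,2-alkyl shift); ring order C (arene) → A → B → lactone.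

Assumption: abietane numbering is used for the polycyclic compounds (target = 6α,12,19-trihydroxy-11,14-dioxoabieta-8,12-dien-20,7β-olide, 4S,5S,6R,7R,10R), and starting materials are counted with every non-hydrogen atom.

**Step 1**
Reactants: 1 hydroquinone; 2 propan-2-ol
Product: 3 2-isopropylbenzene-1,4-diol
Conditions: 85% H3PO4, 75 °C (1 in excess)
Reagents that add atoms: none
Why: Friedel–Crafts alkylation of the electron-rich diol by the 2-propyl cation; all four ring positions are equivalent and excess 1 suppresses dialkylation.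

**Step 2**
Reactants: 3 2-isopropylbenzene-1,4-diol
Product: 4 2-isopropyl-1,4-dimethoxybenzene
Conditions: Me2SO4, K2CO3, acetone, reflux
Reagents that add atoms: dimethyl sulfate, COS(=O)(=O)OC
Why: Williamson-type O-methylation masks the hydroquinone as a dimethyl ether that survives bases, Lewis acids and organometallics and is unmasked oxidatively in step 12.

**Step 3**
Reactants: 4 2-isopropyl-1,4-dimethoxybenzene; 5 methyl chlorooxoacetate
Product: 6 methyl 2-(4-isopropyl-2,5-dimethoxyphenyl)-2-oxoacetate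
Conditions: AlCl3 (1.1 equiv), CH2Cl2, −10 °C
Reagents that add atoms: none
Why: Friedel–Crafts acylation goes para to the isopropyl group and ortho to OMe (the doubly activated, least hindered site), which puts the future C10/C20 unit on C9 and leaves the free ortho position that becomes C8.

**Step 4**
Reactants: 6 methyl 2-(4-isopropyl-2,5-dimethoxyphenyl)-2-oxoacetate
Product: 8 methyl 2-diazo-2-(4-isopropyl-2,5-dimethoxyphenyl)acetate, via tosylhydrazone 7 (not isolated)
Conditions: TsNHNH2, MeOH, 60 °C; then DBU, CH2Cl2, rt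
Reagents that add atoms: 4-methylbenzenesulfonohydrazide, Cc1ccc(cc1)S(=O)(=O)NN
Why: Condensation to the tosylhydrazone and base-induced loss of sulfinate (Bamford–Stevens diazo synthesis) gives the donor/acceptor aryl diazoacetate.

**Step 5**
Reactants: 8 methyl 2-diazo-2-(4-isopropyl-2,5-dimethoxyphenyl)acetate; 9 cyclopentanone
Product: 10 methyl (S)-1-(4-isopropyl-2,5-dimethoxyphenyl)-2-oxocyclohexane-1-carboxylate
Conditions: Sc(OTf)3 (10 mol%), chiral C2-symmetric N,N′-dioxide ligand (11 mol%, antipode chosen to give (S)-10), 9 (3 equiv), 4 Å MS, CH2Cl2, −20 °C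
Reagents that add atoms: none
Why: Proposed new method: the chiral Sc(III)–N,N′-dioxide Lewis acid activates cyclopentanone, the nucleophilic diazo carbon of the electron-rich diazo ester 8 adds through one enantioface to give a β-(scandium-alkoxy) diazonium ion, and antiperiplanar 1,2-shift of a ring CH2 with loss of N2 (both ring bonds are equivalent, so there is no regiochemical issue) expands the ring to the cyclohexanone (ring A) and fixes the quaternary C10 as (S) with the aryl group and C20 already attached; the closest known reaction type is the Lewis-acid-catalysed Tiffeneau–Demjanov/Roskamp-type homologation of ketones with α-alkyl-α-diazo esters or aryldiazomethanes (including enantioselective Sc/N,N′-dioxide versions), which has not been shown for α-aryl-α-diazoacetates with simple cycloalkanones.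

**Step 6**
Reactants: 10 methyl (S)-1-(4-isopropyl-2,5-dimethoxyphenyl)-2-oxocyclohexane-1-carboxylate; 11 iodomethane
Product: 12 methyl (1S)-1-(4-isopropyl-2,5-dimethoxyphenyl)-3-methyl-2-oxocyclohexane-1-carboxylate (both C3 epimers)
Conditions: LiHMDS, THF, −78 °C; then MeI, −78 to −20 °C
Reagents that add atoms: none
Why: Lithium enolate alkylation at the only enolisable position (C4); the new centre is left as a mixture because it is planarised again in step 7.

**Step 7**
Reactants: 12 methyl (1S)-1-(4-isopropyl-2,5-dimethoxyphenyl)-3-methyl-2-oxocyclohexane-1-carboxylate; 13 formaldehyde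
Product: 15 (1S,5R)-1-(4-isopropyl-2,5-dimethoxyphenyl)-5-methyl-3-oxabicyclo[3.3.1]nonane-2,9-dione, via lithium aldolate 14 (not isolated)
Conditions: LiHMDS, THF, −78 °C; CH2O (gas, cracked paraformaldehyde), −78 to 0 °C; pH 7 buffer
Reagents that add atoms: none
Why: The enolate–formaldehyde aldol is reversible and only the adduct with CH2O⁻ cis to CO2Me can lactonise (intramolecular transesterification to the bicyclo[3.3.1] δ-lactone), so this thermodynamic trap fixes the C4 quaternary centre with C19 cis to C20.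

**Step 8**
Reactants: 15 (1S,5R)-1-(4-isopropyl-2,5-dimethoxyphenyl)-5-methyl-3-oxabicyclo[3.3.1]nonane-2,9-dione; 16 vinylmagnesium bromide
Product: 17 (1S,5R)-9-ethenyl-9-hydroxy-1-(4-isopropyl-2,5-dimethoxyphenyl)-5-methyl-3-oxabicyclo[3.3.1]nonan-2-one (C9 configuration not assigned)
Conditions: CeCl3 (anhydrous), THF, −78 °C; aq. NH4Cl at −78 °C
Reagents that add atoms: none
Why: Organocerium (Imamoto) 1,2-addition to the non-enolisable bridging ketone, which is more electrophilic than the hindered lactone; the carbinol configuration is irrelevant because C5 is ionised in step 9.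

**Step 9**
Reactants: 17 (1S,5R)-9-ethenyl-9-hydroxy-1-(4-isopropyl-2,5-dimethoxyphenyl)-5-methyl-3-oxabicyclo[3.3.1]nonan-2-one
Product: 18 (4S,10R)-11,14-dimethoxyabieta-5,8,11,13-tetraen-20,19-olide (19,20-lactone, C20 carbonyl)
Conditions: TfOH (10 mol%), HFIP–CH2Cl2, −20 to 0 °C
Reagents that add atoms: none
Why: Acid ionises the tertiary allylic alcohol to an allyl cation whose terminus (C7) lies in the plane of the aryl group and is captured by the only free ortho carbon (C8, ortho to OMe) in an intramolecular Friedel–Crafts alkylation that closes ring B as the Δ5 olefin.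

**Step 10**
Reactants: 18 (4S,10R)-11,14-dimethoxyabieta-5,8,11,13-tetraen-20,19-olide
Product: 19 (4S,5S,10R)-11,14-dimethoxyabieta-6,8,11,13-tetraen-20,19-olide (5α-H)
Conditions: t-BuOK (0.5 equiv), DMSO, 25 °C, argon; aq. NH4Cl
Reagents that add atoms: none
Why: Base-mediated 1,3-prototropic shift through the benzylic/allylic C7 anion (the 1,4- to 1,2-dihydronaphthalene isomerisation) moves the double bond into conjugation and sets C5 under thermodynamic control, because with ring A locked as a chair by the lactone the C6 arm takes the equatorial position, so H-5 is α (trans A/B).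

**Step 11**
Reactants: 19 (4S,5S,10R)-11,14-dimethoxyabieta-6,8,11,13-tetraen-20,19-olide
Product: 22 (4S,5S,6R,7R,10R)-6α,19-dihydroxy-11,14-dimethoxyabieta-8,11,13-trien-20,7β-olide, via lithium carboxylate 20 (not isolated), via epoxy carboxylate 21 (not isolated)
Conditions: LiOH, dioxane–H2O, 60 °C; then 0 °C, NaHCO3 (pH 8), acetone, Oxone; Na2S2O3
Reagents that add atoms: lithium hydroxide, [Li+].[OH-]; potassium peroxymonosulfate (Oxone, acting through dimethyldioxirane), [K+].[O-]S(=O)(=O)OO
Why: Saponification frees the C20 carboxylate, dimethyldioxirane made in situ epoxidises the styrene-type Δ6 bond from the α-face (the β-face is covered by the axial C19/C20 groups), and the carboxylate opens the epoxide anti at the benzylic, o-methoxy-activated C7 (epoxide-opening lactonisation), which gives the 7β-O lactone, the 6α-OH and the free 19-OH.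

**Step 12**
Reactants: 22 (4S,5S,6R,7R,10R)-6α,19-dihydroxy-11,14-dimethoxyabieta-8,11,13-trien-20,7β-olide
Product: 23 (4S,5S,6R,7R,10R)-6α,19-dihydroxy-11,14-dioxoabieta-8,12-dien-20,7β-olide
Conditions: (NH4)2Ce(NO3)6 (2.5 equiv), MeCN–H2O, 0 °C, 15 min
Reagents that add atoms: water, O
Why: Ceric ammonium nitrate oxidative demethylation of the p-dimethoxyarene gives the p-quinone (carbonyl oxygen from water), and the lactone and both alcohols tolerate the short, cold reaction.

**Step 13**
Reactants: 23 (4S,5S,6R,7R,10R)-6α,19-dihydroxy-11,14-dioxoabieta-8,12-dien-20,7β-olide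
Product: 25 (4S,5S,6R,7R,10R)-6α,12,19-trihydroxy-11,14-dioxoabieta-8,12-dien-20,7β-olide, via quinone epoxide 24 (not isolated)
Conditions: 30% H2O2, Na2CO3, THF–H2O, 0 °C to rt; then 1 M HCl
Reagents that add atoms: hydrogen peroxide, OO
Why: Weitz–Scheffer nucleophilic epoxidation of the less substituted quinone C=C (C12=C13; C8=C9 is tetrasubstituted) followed by base-induced E1cB opening from the acidic C12–H gives the 12-hydroxyquinone with the isopropyl group left on C13, and no stereocentre is touched.

**Compound list**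
1 | hydroquinone | Oc1ccc(O)cc1 | starting material
2 | propan-2-ol | CC(C)O | starting material
3 | 2-isopropylbenzene-1,4-diol | CC(C)c1cc(O)ccc1O | intermediate
4 | 2-isopropyl-1,4-dimethoxybenzene | COc1ccc(OC)c(C(C)C)c1 | intermediate
5 | methyl chlorooxoacetate | COC(=O)C(Cl)=O | starting material
6 | methyl 2-(4-isopropyl-2,5-dimethoxyphenyl)-2-oxoacetate | COC(=O)C(=O)c1cc(OC)c(C(C)C)cc1OC | intermediate
7 | tosylhydrazone of 6 | COC(=O)C(=NNS(=O)(=O)c1ccc(C)cc1)c1cc(OC)c(C(C)C)cc1OC | intermediate
8 | methyl 2-diazo-2-(4-isopropyl-2,5-dimethoxyphenyl)acetate | COC(=O)C(=[N+]=[N-])c1cc(OC)c(C(C)C)cc1OC | intermediate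
9 | cyclopentanone | O=C1CCCC1 | starting material
10 | methyl (S)-1-(4-isopropyl-2,5-dimethoxyphenyl)-2-oxocyclohexane-1-carboxylate | COC(=O)[C@]1(c2cc(OC)c(C(C)C)cc2OC)CCCCC1=O | intermediate
11 | iodomethane | CI | starting material
12 | methyl (1S)-1-(4-isopropyl-2,5-dimethoxyphenyl)-3-methyl-2-oxocyclohexane-1-carboxylate (C3 epimers) | COC(=O)[C@]1(c2cc(OC)c(C(C)C)cc2OC)CCCC(C)C1=O | intermediate
13 | formaldehyde | C=O | starting material
14 | lithium alkoxide of methyl (1S,3R)-3-(hydroxymethyl)-1-(4-isopropyl-2,5-dimethoxyphenyl)-3-methyl-2-oxocyclohexane-1-carboxylate (CH2O⁻ cis to CO2Me) | [Li+].COC(=O)[C@]1(c2cc(OC)c(C(C)C)cc2OC)CCC[C@](C)(C[O-])C1=O | intermediate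
15 | (1S,5R)-1-(4-isopropyl-2,5-dimethoxyphenyl)-5-methyl-3-oxabicyclo[3.3.1]nonane-2,9-dione | O=C1OC[C@@]2(C)CCC[C@]1(c3cc(OC)c(C(C)C)cc3OC)C2=O | intermediate
16 | vinylmagnesium bromide | C=C[Mg]Br | starting material
17 | (1S,5R)-9-ethenyl-9-hydroxy-1-(4-isopropyl-2,5-dimethoxyphenyl)-5-methyl-3-oxabicyclo[3.3.1]nonan-2-one (C9 unassigned) | O=C1OC[C@@]2(C)CCC[C@]1(c3cc(OC)c(C(C)C)cc3OC)C2(O)C=C | intermediate
18 | (4S,10R)-11,14-dimethoxyabieta-5,8,11,13-tetraen-20,19-olide | COc1cc(C(C)C)c(OC)c2c1[C@]34CCC[C@](C)(COC3=O)C4=CC2 | intermediate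
19 | (4S,5S,10R)-11,14-dimethoxyabieta-6,8,11,13-tetraen-20,19-olide | COc1cc(C(C)C)c(OC)c2c1[C@]34CCC[C@](C)(COC3=O)[C@@H]4C=C2 | intermediate
20 | lithium (4S,5S,10R)-19-hydroxy-11,14-dimethoxyabieta-6,8,11,13-tetraen-20-oate | [Li+].COc1cc(C(C)C)c(OC)c2c1[C@@]3(C(=O)[O-])CCC[C@](C)(CO)[C@@H]3C=C2 | intermediate
21 | lithium 6α,7α-epoxy-19-hydroxy-11,14-dimethoxyabieta-8,11,13-trien-20-oate | [Li+].COc1cc(C(C)C)c(OC)c2c1[C@@]3(C(=O)[O-])CCC[C@](C)(CO)[C@@H]3[C@H]4O[C@@H]24 | intermediate
22 | (4S,5S,6R,7R,10R)-6α,19-dihydroxy-11,14-dimethoxyabieta-8,11,13-trien-20,7β-olide | COc1cc(C(C)C)c(OC)c2c1[C@]34CCC[C@](C)(CO)[C@@H]4[C@@H](O)[C@@H]2OC3=O | intermediate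
23 | (4S,5S,6R,7R,10R)-6α,19-dihydroxy-11,14-dioxoabieta-8,12-dien-20,7β-olide | CC(C)C1=CC(=O)C2=C(C1=O)[C@H]1OC(=O)[C@@]23CCC[C@](C)(CO)[C@@H]3[C@H]1O | intermediate
24 | 12,13-epoxide of 23 (epoxide configuration unassigned) | CC(C)C12OC1C(=O)C3=C(C2=O)[C@H]4OC(=O)[C@@]35CCC[C@](C)(CO)[C@@H]5[C@H]4O | intermediate
25 | (4S,5S,6R,7R,10R)-6α,12,19-trihydroxy-11,14-dioxoabieta-8,12-dien-20,7β-olide (CNP0339604.1) | CC(C)C1=C(O)C(=O)C2=C(C1=O)[C@H]1OC(=O)[C@@]23CCC[C@](C)(CO)[C@@H]3[C@H]1O | target

**Totals**
Total step count: 13. Longest linear sequence: 13 steps (1 → 25).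

**Three steps most likely to fail**

Step 5 (the proposed ring expansion; a donor/acceptor diazo ester may be too weak a nucleophile or may decompose on the Lewis acid). The fallback uses known chemistry, sets out from 3 and comes back at 10. Compound 3 is oxidised with O2 and catalytic Co(salen) to 2-isopropyl-1,4-benzoquinone F1. Cyclohexanone and dimethyl carbonate (NaH, THF) give methyl 2-oxocyclohexane-1-carboxylate F2. A cinchona-alkaloid-catalysed enantioselective conjugate addition of F2 to F1 (organocatalytic α-arylation of β-keto esters with quinones, attack at the quinone carbon para to the isopropyl group, then aromatisation) gives methyl (S)-1-(2,5-dihydroxy-4-isopropylphenyl)-2-oxocyclohexane-1-carboxylate F3. O-methylation of both phenols (Me2SO4, K2CO3) gives 10.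

Step 10 (the Δ5/Δ6 equilibrium may be incomplete, or the base may attack the lactone). The fallback sets out from 18 and comes back at 19. mCPBA converts 18 into the 5,6-epoxide of 18 F4. BF3·OEt2 opens it at tertiary C5 with a 1,2-hydride shift from C6 (Meinwald rearrangement) to (4S,5S,10R)-11,14-dimethoxy-6-oxoabieta-8,11,13-trien-20,19-olide F5, whose C5–H is now α to a carbonyl and is equilibrated with DBU to the trans ring fusion. NaBH4 delivers hydride from the open α-face to give 6β-hydroxy-11,14-dimethoxyabieta-8,11,13-trien-20,19-olide F6. Burgess reagent then eliminates syn toward C7 (H-5 is α and cannot be reached) to give 19.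

Step 11 (the carboxylate may open the epoxide at C6 to a γ-lactone, or the hindered lactone may resist hydrolysis). The fallback sets out from 19 and comes back at 22. Hydroboration–oxidation (BH3·THF, then NaBO3) from the α-face puts the hydroxyl on C6 and gives 6α-hydroxy-11,14-dimethoxyabieta-8,11,13-trien-20,19-olide F7. LiOH opens the 19,20-lactone to lithium 6α,19-dihydroxy-11,14-dimethoxyabieta-8,11,13-trien-20-oate F8. DDQ abstracts the benzylic C7 hydride and the C20 carboxylate traps the o-methoxybenzyl cation from the β-face, which can only give the 20,7β-lactone 22.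

**Further compounds**
F1 | step 5 | 2-isopropyl-1,4-benzoquinone | CC(C)C1=CC(=O)C=CC1=O
F2 | step 5 | methyl 2-oxocyclohexane-1-carboxylate | COC(=O)C1CCCCC1=O
F3 | step 5 | methyl (S)-1-(2,5-dihydroxy-4-isopropylphenyl)-2-oxocyclohexane-1-carboxylate | COC(=O)[C@]1(c2cc(O)c(C(C)C)cc2O)CCCCC1=O
F4 | step 10 | 5,6-epoxide of 18 (epoxide configuration unassigned) | COc1cc(C(C)C)c(OC)c2c1[C@]34CCC[C@](C)(COC3=O)C45OC5C2
F5 | step 10 | (4S,5S,10R)-11,14-dimethoxy-6-oxoabieta-8,11,13-trien-20,19-olide | COc1cc(C(C)C)c(OC)c2c1[C@]34CCC[C@](C)(COC3=O)[C@@H]4C(=O)C2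
F6 | step 10 | 6β-hydroxy-11,14-dimethoxyabieta-8,11,13-trien-20,19-olide | COc1cc(C(C)C)c(OC)c2c1[C@]34CCC[C@](C)(COC3=O)[C@@H]4[C@H](O)C2
F7 | step 11 | 6α-hydroxy-11,14-dimethoxyabieta-8,11,13-trien-20,19-olide | COc1cc(C(C)C)c(OC)c2c1[C@]34CCC[C@](C)(COC3=O)[C@@H]4[C@@H](O)C2
F8 | step 11 | lithium 6α,19-dihydroxy-11,14-dimethoxyabieta-8,11,13-trien-20-oate | [Li+].COc1cc(C(C)C)c(OC)c2c1[C@@]3(C(=O)[O-])CCC[C@](C)(CO)[C@@H]3[C@@H](O)C2
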